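**Retrosynthetic overview**
- Both prenyl groups are removed last, leaving 6,6'-dibromo-1,3'-biindole (twofold Stille coupling at the end).
- The pyrrole ring of the upper (N–H) indole is opened at N1–C2 to an o-nitroaryl enamine (Leimgruber–Batcho reductive ring closure).
- Key C–C bond (future C2–C3 of the upper indole): Mannich-type condensation of the benzylic carbanion of 6-bromo-1-(4-bromo-2-nitrobenzyl)indole with the formamidinium carbon of Bredereck's reagent.
- The N-benzyl bond is cut to 6-bromoindole and 4-bromo-2-nitrobenzyl bromide, the latter from 4-bromo-2-nitrotoluene.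
- Ring order: the lower indole is bought intact; the upper indole ring is built on its nitrogen substituent.

Assumption: the target has no stereocentre and no stereogenic double bond, so it is achiral and needs no stereocontrol.

The key condensation (step 3) is argued by analogy to acceptor-substituted o-nitrotoluenes; it has not been checked against a literature example on this exact substrate.

**Step 1**
Reactants: 1 4-bromo-2-nitrotoluene
Product: 2 4-bromo-1-(bromomethyl)-2-nitrobenzene
Conditions: NBS (1.1 equiv), AIBN (5 mol %), PhCF3, reflux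
Reagents that add atoms: N-bromosuccinimide, O=C1CCC(=O)N1Br
Why: Wohl–Ziegler radical bromination attacks the only benzylic C–H type, and the nitro-deactivated ring resists electrophilic bromination, so near-stoichiometric NBS gives the monobromide.

**Step 2**
Reactants: 2 4-bromo-1-(bromomethyl)-2-nitrobenzene, 3 6-bromo-1H-indole
Product: 5 6-bromo-1-(4-bromo-2-nitrobenzyl)-1H-indole, via sodium 6-bromoindol-1-ide 4 (not isolated)
Conditions: NaH (1.05 equiv), DMF, 0 °C; then 2 (1.0 equiv), 0 °C to rt
Reagents that add atoms: none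
Why: SN2 N-alkylation of the pre-formed sodium indolide in a dipolar aprotic solvent goes on nitrogen rather than C3, and keeping base and bromide near 1:1 avoids deprotonating the acidic benzylic CH2 of the product.

**Step 3**
Reactants: 5 6-bromo-1-(4-bromo-2-nitrobenzyl)-1H-indole, 6 tert-butoxybis(dimethylamino)methane (Bredereck's reagent)
Product: 8 2-(4-bromo-2-nitrophenyl)-2-(6-bromo-1H-indol-1-yl)-N,N-dimethylethen-1-amine, via aminal Mannich adduct 7 (not isolated)
Conditions: 6 (3 equiv), DMF, 100 °C, Ar; used crude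
Reagents that add atoms: none
Why: In this intermolecular Mannich-type condensation (Leimgruber–Batcho/Bredereck aminomethylenation), tert-butoxide released from 6 deprotonates the CH2 acidified by the ortho-nitroaryl ring and the N-indolyl group, the carbanion adds to the formamidinium carbon to make the new C–C bond, and aminal 7 loses dimethylamine to give the push–pull enamine as an E/Z mixture whose geometry is irrelevant.

**Step 4**
Reactants: 8 2-(4-bromo-2-nitrophenyl)-2-(6-bromo-1H-indol-1-yl)-N,N-dimethylethen-1-amine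
Product: 10 6-bromo-1-(6-bromo-1H-indol-3-yl)-1H-indole, via amino enamine 9 (not isolated)
Conditions: Fe powder (8 equiv), AcOH/EtOH (1:1), 80 °C
Reagents that add atoms: none
Why: In this Leimgruber–Batcho reductive cyclisation, Fe/AcOH reduces only the nitro group (aryl bromides are untouched) and the aniline adds to the protonated enamine carbon and expels dimethylamine to aromatise to the indole; no stereocentre is formed.

**Step 5**
Reactants: 10 6-bromo-1-(6-bromo-1H-indol-3-yl)-1H-indole, 11 tributyl(3-methylbut-2-en-1-yl)stannane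
Product: 12 6-(3-methylbut-2-en-1-yl)-1-[6-(3-methylbut-2-en-1-yl)-1H-indol-3-yl]-1H-indole
Conditions: 11 (2.6 equiv), Pd(PPh3)4 (10 mol %), DMF, 100 °C, Ar
Reagents that add atoms: none
Why: In this twofold Stille coupling with zerovalent palladium, reductive elimination from the prenyl–palladium–aryl species occurs at the unhindered CH2 terminus to give the linear prenyl arene, and the neutral conditions tolerate the free indole N–H.

**Compound list**
1 | 4-bromo-2-nitrotoluene (4-bromo-1-methyl-2-nitrobenzene) | Cc1ccc(Br)cc1[N+](=O)[O-] | starting material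
2 | 4-bromo-1-(bromomethyl)-2-nitrobenzene | BrCc1ccc(Br)cc1[N+](=O)[O-] | intermediate
3 | 6-bromo-1H-indole | Brc1ccc2cc[nH]c2c1 | starting material
4 | sodium 6-bromoindol-1-ide (formed in the flask) | [Na+].Brc1ccc2cc[n-]c2c1 | intermediate
5 | 6-bromo-1-(4-bromo-2-nitrobenzyl)-1H-indole | Brc1ccc2ccn(Cc3ccc(Br)cc3[N+](=O)[O-])c2c1 | intermediate
6 | tert-butoxybis(dimethylamino)methane (Bredereck's reagent) | CC(C)(C)OC(N(C)C)N(C)C | starting material
7 | 2-(4-bromo-2-nitrophenyl)-2-(6-bromo-1H-indol-1-yl)-N,N,N',N'-tetramethylethane-1,1-diamine (racemic aminal Mannich adduct, formed in the flask) | CN(C)C(N(C)C)C(c1ccc(Br)cc1[N+](=O)[O-])n1ccc2ccc(Br)cc21 | intermediate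
8 | 2-(4-bromo-2-nitrophenyl)-2-(6-bromo-1H-indol-1-yl)-N,N-dimethylethen-1-amine (E/Z mixture, geometry not defined) | CN(C)C=C(c1ccc(Br)cc1[N+](=O)[O-])n1ccc2ccc(Br)cc21 | intermediate
9 | 2-(2-amino-4-bromophenyl)-2-(6-bromo-1H-indol-1-yl)-N,N-dimethylethen-1-amine (E/Z mixture, formed in the flask) | CN(C)C=C(c1ccc(Br)cc1N)n1ccc2ccc(Br)cc21 | intermediate
10 | 6-bromo-1-(6-bromo-1H-indol-3-yl)-1H-indole (6,6'-dibromo-1,3'-biindole) | Brc1ccc2c(-n3ccc4ccc(Br)cc43)c[nH]c2c1 | intermediate
11 | tributyl(3-methylbut-2-en-1-yl)stannane | CC(C)=CC[Sn](CCCC)(CCCC)CCCC | starting material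
12 | 6-(3-methylbut-2-en-1-yl)-1-[6-(3-methylbut-2-en-1-yl)-1H-indol-3-yl]-1H-indole (achiral) | CC(C)=CCc1ccc2c(-n3ccc4ccc(CC=C(C)C)cc43)c[nH]c2c1 | target

**Totals**
Total step count: 5. Longest linear sequence: 5 steps (1 → 2 → 5 → 8 → 10 → 12).

**Three steps most likely to fail**

Step 3 (key condensation). The benzylic carbon is secondary and more hindered than in a simple o-nitrotoluene, and o-nitrobenzyl anions can undergo internal redox at 100 °C. The fallback sets out from 5 and comes back at 10; it replaces the aminomethylenation by a low-temperature Claisen condensation (Reissert indole synthesis). Compound 5 is condensed with diethyl oxalate (KOt-Bu, THF, 0 °C to rt) to give ethyl 3-(4-bromo-2-nitrophenyl)-3-(6-bromo-1H-indol-1-yl)-2-oxopropanoate F1. Fe powder in AcOH at 80 °C reduces the nitro group and the aniline closes onto the ketone to give ethyl 6-bromo-3-(6-bromo-1H-indol-1-yl)-1H-indole-2-carboxylate F2. LiOH in THF/MeOH/H2O gives 6-bromo-3-(6-bromo-1H-indol-1-yl)-1H-indole-2-carboxylic acid F3. Protodecarboxylation with Ag2CO3 (10 mol %) and AcOH in DMSO at 120 °C, which leaves the aryl bromides alone, returns 10.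

Step 5 (twofold prenylation). Risks are some branched (reverse-prenyl) coupling, a stalled mono-coupled product and tin residues. The fallback sets out from 10 and comes back at 12; it reverses the polarity of the coupling partners. Miyaura borylation of 10 (B2pin2, Pd(dppf)Cl2, KOAc, dioxane, 90 °C) gives 6-(4,4,5,5-tetramethyl-1,3,2-dioxaborolan-2-yl)-1-[6-(4,4,5,5-tetramethyl-1,3,2-dioxaborolan-2-yl)-1H-indol-3-yl]-1H-indole F4. Allyl–aryl Suzuki–Miyaura coupling of F4 with 1-bromo-3-methylbut-2-ene (Pd(PPh3)4, K2CO3, THF/H2O, 60 °C) then gives 12, the aryl group being delivered to the unhindered terminus of the π-prenyl palladium intermediate.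

Step 1 (benzylic bromination). Risks are incomplete conversion and over-bromination to the dibromide on a deactivated ring. The fallback sets out from 1 and comes back at 2; it replaces the radical step by ionic chemistry. Compound 1 is condensed with N,N-dimethylformamide dimethyl acetal (DMF, 110 °C) to give (E)-2-(4-bromo-2-nitrophenyl)-N,N-dimethylethen-1-amine F5. NaIO4 in THF/H2O at rt cleaves the enamine double bond to 4-bromo-2-nitrobenzaldehyde F6. NaBH4 in MeOH at 0 °C gives (4-bromo-2-nitrophenyl)methanol F7, and PBr3 in CH2Cl2 at 0 °C gives 2.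

**Further compounds**
F1 | step 3 | ethyl 3-(4-bromo-2-nitrophenyl)-3-(6-bromo-1H-indol-1-yl)-2-oxopropanoate (racemic) | CCOC(=O)C(=O)C(c1ccc(Br)cc1[N+](=O)[O-])n1ccc2ccc(Br)cc21
F2 | step 3 | ethyl 6-bromo-3-(6-bromo-1H-indol-1-yl)-1H-indole-2-carboxylate | CCOC(=O)c1[nH]c2cc(Br)ccc2c1-n1ccc2ccc(Br)cc21
F3 | step 3 | 6-bromo-3-(6-bromo-1H-indol-1-yl)-1H-indole-2-carboxylic acid | OC(=O)c1[nH]c2cc(Br)ccc2c1-n1ccc2ccc(Br)cc21
F4 | step 5 | 6-(4,4,5,5-tetramethyl-1,3,2-dioxaborolan-2-yl)-1-[6-(4,4,5,5-tetramethyl-1,3,2-dioxaborolan-2-yl)-1H-indol-3-yl]-1H-indole | CC1(C)OB(OC1(C)C)c1ccc2c(-n3ccc4ccc(B5OC(C)(C)C(C)(C)O5)cc43)c[nH]c2c1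
F5 | step 1 | (E)-2-(4-bromo-2-nitrophenyl)-N,N-dimethylethen-1-amine | CN(C)/C=C/c1ccc(Br)cc1[N+](=O)[O-]
F6 | step 1 | 4-bromo-2-nitrobenzaldehyde | O=Cc1ccc(Br)cc1[N+](=O)[O-]
F7 | step 1 | (4-bromo-2-nitrophenyl)methanol | OCc1ccc(Br)cc1[N+](=O)[O-]
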